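**Retrosynthetic overview**

1. Ring numbering: C-1 = C(OH)Me, C-2 = CH carrying the vinyl carbinol chain, C-3 = quaternary C, C-4 = CHBr, C-5 and C-6 = CH2. The enabling feature is that the oxygen-bearing C-1 lies between C-6 and C-2, with the quaternary C-3 next to C-2 and the CHBr carbon 1,4 to C-1. C-6/C-1/C-2/C-3 is therefore the retron of a 2-oxy-1,3-diene (C-1 at the ketone level) and C-4/C-5 that of a two-carbon dienophile, activated by a CHO group on C-4 that is excised later.
2. Target ⇐ desilylation ⇐ Mukaiyama hydration of a C-1 exocyclic methylene ⇐ cross-metathesis of a C-3 allyl group with 2-methylbut-3-en-2-ol ⇐ methylenation of a 4-bromo ketone.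
3. 4-Bromo ketone ⇐ radical reductive decarboxylation ⇐ carboxyl-directed protonation at C-2 ⇐ catalytic asymmetric Diels–Alder reaction of a (Z)-configured 2-silyloxy triene with 2-bromoacrolein. This forms C-5–C-6 and C-3–C-4 and closes the only ring.
4. Triene ⇐ acetylacetone (C-6, C-1, C-2, C-3 and the C-3 methyl) + a five-carbon iodide cut from (S)-linalool (the whole vinyl carbinol chain with its stereocentre) + an allylstannane.
5. Stereochemical relay: catalyst → C-3; the C-4 carboxyl group → C-2 (internal proton delivery); the equatorial C-2 chain then fixes the chair for C-4 (axial H-atom transfer, both C-4 epimers converge) and for C-1 (equatorial O2 capture).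

Key step: step 9

Remark: (S)-(+)-linalool of high enantiomeric purity and 2-bromoacrolein are taken as purchased. The catalyst antipode in step 9 is assigned from the preference, as recalled, of the (S)-tryptophan-derived catalyst for re-face attack at C-2 of 2-bromoacrolein, so the (R)-series is specified; this sense should be confirmed on the first run.

**Route**

Step 1
Reactants: 1 (S)-(+)-linalool
Product: 2 triethyl{[(3S)-3,7-dimethylocta-1,6-dien-3-yl]oxy}silane
Conditions: Et3SiOTf, 2,6-lutidine, CH2Cl2, −78 → 0 °C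
Reagents that add atoms: triethylsilyl trifluoromethanesulfonate, CC[Si](CC)(CC)OS(=O)(=O)C(F)(F)F
Why: Silyl ether protection of the tertiary alcohol with a silyl triflate and a hindered base; the stereocentre comes from the chiral pool and is not touched.

Step 2
Reactants: 2 triethyl{[(3S)-3,7-dimethylocta-1,6-dien-3-yl]oxy}silane
Product: 3 (4S)-4-methyl-4-[(triethylsilyl)oxy]hex-5-enal
Conditions: O3 (1 equiv, Sudan Red 7B end-point), CH2Cl2, −78 °C; then Me2S, −78 → 23 °C
Reagents that add atoms: ozone, [O-][O+]=O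
Why: Ozonolysis with limiting ozone should cleave the electron-rich trisubstituted alkene well ahead of the monosubstituted vinyl group.

Step 3
Reactants: 3 (4S)-4-methyl-4-[(triethylsilyl)oxy]hex-5-enal
Product: 4 (4S)-4-methyl-4-[(triethylsilyl)oxy]hex-5-enoic acid
Conditions: NaClO2, NaH2PO4, 2-methyl-2-butene, t-BuOH/H2O, 0 → 23 °C
Reagents that add atoms: sodium chlorite, [Na+].[O-]Cl=O
Why: Lindgren–Pinnick oxidation of the aldehyde; buffered chlorite should leave the vinyl group and the silyl ether alone.

Step 4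
Reactants: 4 (4S)-4-methyl-4-[(triethylsilyl)oxy]hex-5-enoic acid
Product: 5 triethyl{[(3S)-5-iodo-3-methylpent-1-en-3-yl]oxy}silane
Conditions: PhI(OAc)2, I2, cyclohexane, hν (tungsten lamp), 40 °C
Reagents that add atoms: iodine, [I][I]
Why: Suárez iododecarboxylation (radical Hunsdiecker type): the acyl hypoiodite loses CO2 and the primary radical is trapped by iodine, shortening the chain to the five carbons needed; the remote carbinol is not involved.

Step 5
Reactants: 5 triethyl{[(3S)-5-iodo-3-methylpent-1-en-3-yl]oxy}silane; 6 pentane-2,4-dione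
Product: 7 3-{(3S)-3-methyl-3-[(triethylsilyl)oxy]pent-4-en-1-yl}pentane-2,4-dione
Conditions: K2CO3, acetone, reflux
Reagents that add atoms: none
Why: C-alkylation of the acetylacetone enolate by an unhindered primary iodide (SN2).

Step 6
Reactants: 7 3-{(3S)-3-methyl-3-[(triethylsilyl)oxy]pent-4-en-1-yl}pentane-2,4-dione
Product: 8 (2Z)-3-{(3S)-3-methyl-3-[(triethylsilyl)oxy]pent-4-en-1-yl}-4-oxopent-2-en-2-yl trifluoromethanesulfonate
Conditions: NaH, THF, 0 °C; then Tf2O, −78 → 0 °C
Reagents that add atoms: trifluoromethanesulfonic anhydride, O=S(=O)(OS(=O)(=O)C(F)(F)F)C(F)(F)F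
Why: Enol triflate formation: O-sulfonylation of the chelated, U-shaped sodium enolate should give the (Z)-triflate (OTf cis to acetyl), and the symmetry of the diketone removes any regiochemical question.

Step 7
Reactants: 8 (2Z)-3-{(3S)-3-methyl-3-[(triethylsilyl)oxy]pent-4-en-1-yl}-4-oxopent-2-en-2-yl trifluoromethanesulfonate; 9 allyltributylstannane
Product: 10 (3Z)-4-methyl-3-{(3S)-3-methyl-3-[(triethylsilyl)oxy]pent-4-en-1-yl}hepta-3,6-dien-2-one
Conditions: Pd(PPh3)4 (5 mol %), LiCl, THF, 55 °C
Reagents that add atoms: none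
Why: Stille coupling of a β-acyl vinyl triflate proceeds with retention of alkene geometry, so the allyl group ends cis to the acetyl group on the tetrasubstituted alkene.

Step 8
Reactants: 10 (3Z)-4-methyl-3-{(3S)-3-methyl-3-[(triethylsilyl)oxy]pent-4-en-1-yl}hepta-3,6-dien-2-one
Product: 11 {[(3Z)-4-methyl-3-{(3S)-3-methyl-3-[(triethylsilyl)oxy]pent-4-en-1-yl}hepta-1,3,6-trien-2-yl]oxy}tri(propan-2-yl)silane
Conditions: LiN(i-Pr)2, THF, −78 °C; then i-Pr3SiOTf, −78 → 0 °C
Reagents that add atoms: triisopropylsilyl trifluoromethanesulfonate, CC(C)[Si](OS(=O)(=O)C(F)(F)F)(C(C)C)C(C)C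
Why: Silyl enol ether formation by kinetic deprotonation of the enone at its α′-methyl group (cross-conjugated dienolate) and O-silylation; the geometry of the tetrasubstituted alkene is not affected.

Step 9
Reactants: 11 {[(3Z)-4-methyl-3-{(3S)-3-methyl-3-[(triethylsilyl)oxy]pent-4-en-1-yl}hepta-1,3,6-trien-2-yl]oxy}tri(propan-2-yl)silane; 12 2-bromoprop-2-enal
Product: 13 (1S,2S)-1-bromo-2-methyl-3-{(3S)-3-methyl-3-[(triethylsilyl)oxy]pent-4-en-1-yl}-2-(prop-2-en-1-yl)-4-{[tri(propan-2-yl)silyl]oxy}cyclohex-3-ene-1-carbaldehyde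
Conditions: 12 (1.5 equiv), (4R)-2-butyl-4-(1H-indol-3-ylmethyl)-3-(4-methylbenzenesulfonyl)-1,3,2-oxazaborolidin-5-one (20 mol %, from N-tosyl-(R)-tryptophan and BuB(OH)2), CH2Cl2, −78 → −40 °C
Reagents that add atoms: none
Why: A Lewis-acid-catalysed, asynchronous [4+2] cycloaddition in which the boron-bound 2-bromoacrolein is attacked first at its CH2 terminus by the silyl enol ether carbon of 11 (bond C-5–C-6) and then closes at the tetrasubstituted diene terminus (bond C-3–C-4), so the cyclohexene is closed by a suprafacial six-electron cycloaddition that should tolerate the hindered terminus because the first bond is far advanced. The closest known reaction types are the oxazaborolidinone-catalysed Diels–Alder reaction of 2-silyloxy dienes with 2-bromoacrolein and other α-substituted acroleins, and Lewis-acid-promoted cycloadditions of tetrasubstituted 2-silyloxy dienes that build quaternary centres. The regiochemistry is fixed by the 2-silyloxy group, which makes the unsubstituted CH2 the nucleophilic terminus, and only the conjugated diene reacts because the allyl and vinyl groups are isolated alkenes. The quaternary C-3 is set by the catalyst, which should expose the si face of C-2 of the aldehyde (it is the antipode of the catalyst taken to give re attack), combined with the exo position of CHO that α-haloacroleins prefer and the fixed (Z)-geometry of the diene; this places methyl cis to bromine and allyl cis to CHO. The C-4 centre is formed as (S) but serves only as a relay: its carbonyl group directs step 10 and its configuration is set for good in step 11. The step needs facial, exo and regio selectivity together, secured respectively by the indole-shielded catalyst complex, the α-bromine and the siloxy group.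

Step 10
Reactants: 13 (1S,2S)-1-bromo-2-methyl-3-{(3S)-3-methyl-3-[(triethylsilyl)oxy]pent-4-en-1-yl}-2-(prop-2-en-1-yl)-4-{[tri(propan-2-yl)silyl]oxy}cyclohex-3-ene-1-carbaldehyde
Product: 15 (1S,2S,3S)-1-bromo-2-methyl-3-{(3S)-3-methyl-3-[(triethylsilyl)oxy]pent-4-en-1-yl}-4-oxo-2-(prop-2-en-1-yl)cyclohexane-1-carboxylic acid, via enol ether acid 14 (not isolated)
Conditions: NaClO2, NaH2PO4, 2-methyl-2-butene, t-BuOH/H2O, 0 °C; then extraction into wet CH2Cl2, 23 °C
Reagents that add atoms: sodium chlorite, [Na+].[O-]Cl=O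
Why: Proposed new method: a Lindgren–Pinnick oxidation (known) turns the aldehyde into acid 14, whose carboxyl group sits 1,3-syn to the enol ether carbon on the allyl face of the ring and should deliver its proton there through a six-membered transition state faster than external acid at pH 4, so that hydrogen enters cis to CO2H and the side chain ends cis to the ring methyl ((S) at the new centre) before the silyl group is lost; the closest known reaction type is the intramolecular general-acid-catalysed hydrolysis of enol ethers by a neighbouring carboxylic acid.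

Step 11
Reactants: 15 (1S,2S,3S)-1-bromo-2-methyl-3-{(3S)-3-methyl-3-[(triethylsilyl)oxy]pent-4-en-1-yl}-4-oxo-2-(prop-2-en-1-yl)cyclohexane-1-carboxylic acid
Product: 17 (2S,3S,4S)-4-bromo-3-methyl-2-{(3S)-3-methyl-3-[(triethylsilyl)oxy]pent-4-en-1-yl}-3-(prop-2-en-1-yl)cyclohexan-1-one, via thiohydroxamate ester 16 (not isolated)
Conditions: N-hydroxypyridine-2-thione, DCC, DMAP (cat.), CH2Cl2, 0 °C, dark; then t-BuSH (10 equiv), hν (tungsten lamp), 10 °C
Reagents that add atoms: none
Why: Barton reductive decarboxylation: the ester fragments to the α-bromo radical, which should take hydrogen from the thiol on the axial face anti to the axial methyl of the neighbouring quaternary carbon (chair fixed by the equatorial C-2 chain), leaving bromine equatorial and cis to methyl whatever the configuration of the acid.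

Step 12
Reactants: 17 (2S,3S,4S)-4-bromo-3-methyl-2-{(3S)-3-methyl-3-[(triethylsilyl)oxy]pent-4-en-1-yl}-3-(prop-2-en-1-yl)cyclohexan-1-one
Product: 18 (1S,2S,3R)-1-bromo-2-methyl-4-methylidene-3-{(3S)-3-methyl-3-[(triethylsilyl)oxy]pent-4-en-1-yl}-2-(prop-2-en-1-yl)cyclohexane
Conditions: Cp2TiMe2, toluene, 65 °C, dark
Reagents that add atoms: dimethyltitanocene, C[Ti](C)(C1C=CC=C1)C1C=CC=C1
Why: Petasis methylenation converts the hindered ketone under non-basic conditions, so the epimerisable α-centre should keep its configuration (the descriptor changes only because the priorities change).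

Step 13
Reactants: 18 (1S,2S,3R)-1-bromo-2-methyl-4-methylidene-3-{(3S)-3-methyl-3-[(triethylsilyl)oxy]pent-4-en-1-yl}-2-(prop-2-en-1-yl)cyclohexane; 19 2-methylbut-3-en-2-ol
Product: 20 (3E)-5-[(1S,2S,6R)-2-bromo-1-methyl-5-methylidene-6-{(3S)-3-methyl-3-[(triethylsilyl)oxy]pent-4-en-1-yl}cyclohexyl]-2-methylpent-3-en-2-ol
Conditions: second-generation Hoveyda–Grubbs catalyst (5 mol %), 19 (10 equiv), CH2Cl2, 40 °C
Reagents that add atoms: none
Why: Olefin cross-metathesis: only the unhindered allyl group should react with the excess tertiary allylic alcohol, giving the (E)-alkene, while the 1,1-disubstituted methylene and the fully substituted vinyl silyl ether carbinol stay inert.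

Step 14
Reactants: 20 (3E)-5-[(1S,2S,6R)-2-bromo-1-methyl-5-methylidene-6-{(3S)-3-methyl-3-[(triethylsilyl)oxy]pent-4-en-1-yl}cyclohexyl]-2-methylpent-3-en-2-ol
Product: 21 (1S,2S,3S,4S)-4-bromo-3-[(2E)-4-hydroxy-4-methylpent-2-en-1-yl]-1,3-dimethyl-2-{(3S)-3-methyl-3-[(triethylsilyl)oxy]pent-4-en-1-yl}cyclohexan-1-ol
Conditions: Co(acac)2 (20 mol %), PhSiH3, O2 (1 atm), THF/i-PrOH, 0 → 23 °C
Reagents that add atoms: dioxygen, O=O
Why: Mukaiyama hydration (hydrogen-atom transfer from a cobalt hydride): the 1,1-disubstituted alkene reacts in preference, and the tertiary radical at C-1 should be captured by O2 from the equatorial side because the axial C-3 methyl blocks the axial approach, giving equatorial OH and axial methyl as in the hydration of exocyclic alkenes of the labdane series.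

Step 15
Reactants: 21 (1S,2S,3S,4S)-4-bromo-3-[(2E)-4-hydroxy-4-methylpent-2-en-1-yl]-1,3-dimethyl-2-{(3S)-3-methyl-3-[(triethylsilyl)oxy]pent-4-en-1-yl}cyclohexan-1-ol
Product: 22 (1S,2S,3S,4S)-4-bromo-2-[(3S)-3-hydroxy-3-methylpent-4-en-1-yl]-3-[(2E)-4-hydroxy-4-methylpent-2-en-1-yl]-1,3-dimethylcyclohexan-1-ol
Conditions: Bu4NF, THF, 0 → 23 °C
Reagents that add atoms: none
Why: Fluoride-mediated cleavage of the silyl ether; the equatorial neopentyl bromide has no antiperiplanar hydrogen and should survive.

**Compound list**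

1 | (S)-(+)-linalool, (3S)-3,7-dimethylocta-1,6-dien-3-ol | C=C[C@@](C)(O)CCC=C(C)C | starting material
2 | triethyl{[(3S)-3,7-dimethylocta-1,6-dien-3-yl]oxy}silane | C=C[C@@](C)(O[Si](CC)(CC)CC)CCC=C(C)C | intermediate
3 | (4S)-4-methyl-4-[(triethylsilyl)oxy]hex-5-enal | C=C[C@@](C)(O[Si](CC)(CC)CC)CCC=O | intermediate
4 | (4S)-4-methyl-4-[(triethylsilyl)oxy]hex-5-enoic acid | C=C[C@@](C)(O[Si](CC)(CC)CC)CCC(=O)O | intermediate
5 | triethyl{[(3S)-5-iodo-3-methylpent-1-en-3-yl]oxy}silane | C=C[C@@](C)(O[Si](CC)(CC)CC)CCI | intermediate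
6 | pentane-2,4-dione (acetylacetone) | CC(=O)CC(C)=O | starting material
7 | 3-{(3S)-3-methyl-3-[(triethylsilyl)oxy]pent-4-en-1-yl}pentane-2,4-dione | C=C[C@@](C)(O[Si](CC)(CC)CC)CCC(C(C)=O)C(C)=O | intermediate
8 | (2Z)-3-{(3S)-3-methyl-3-[(triethylsilyl)oxy]pent-4-en-1-yl}-4-oxopent-2-en-2-yl trifluoromethanesulfonate (OTf cis to acetyl) | C=C[C@@](C)(O[Si](CC)(CC)CC)CC/C(C(C)=O)=C(\C)OS(=O)(=O)C(F)(F)F | intermediate
9 | allyltributylstannane | C=CC[Sn](CCCC)(CCCC)CCCC | starting material
10 | (3Z)-4-methyl-3-{(3S)-3-methyl-3-[(triethylsilyl)oxy]pent-4-en-1-yl}hepta-3,6-dien-2-one (allyl cis to acetyl) | C=C[C@@](C)(O[Si](CC)(CC)CC)CC/C(C(C)=O)=C(\C)CC=C | intermediate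
11 | {[(3Z)-4-methyl-3-{(3S)-3-methyl-3-[(triethylsilyl)oxy]pent-4-en-1-yl}hepta-1,3,6-trien-2-yl]oxy}tri(propan-2-yl)silane | C=C[C@@](C)(O[Si](CC)(CC)CC)CC/C(C(=C)O[Si](C(C)C)(C(C)C)C(C)C)=C(\C)CC=C | intermediate
12 | 2-bromoprop-2-enal (2-bromoacrolein) | C=C(Br)C=O | starting material
13 | (1S,2S)-1-bromo-2-methyl-3-{(3S)-3-methyl-3-[(triethylsilyl)oxy]pent-4-en-1-yl}-2-(prop-2-en-1-yl)-4-{[tri(propan-2-yl)silyl]oxy}cyclohex-3-ene-1-carbaldehyde (Br cis to methyl, CHO cis to allyl) | CC(C)[Si](C(C)C)(C(C)C)OC1=C(CC[C@](C)(O[Si](CC)(CC)CC)C=C)[C@](C)(CC=C)[C@](Br)(C=O)CC1 | intermediate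
14 | (1S,2S)-1-bromo-2-methyl-3-{(3S)-3-methyl-3-[(triethylsilyl)oxy]pent-4-en-1-yl}-2-(prop-2-en-1-yl)-4-{[tri(propan-2-yl)silyl]oxy}cyclohex-3-ene-1-carboxylic acid (not isolated) | CC(C)[Si](C(C)C)(C(C)C)OC1=C(CC[C@](C)(O[Si](CC)(CC)CC)C=C)[C@](C)(CC=C)[C@](Br)(C(=O)O)CC1 | intermediate
15 | (1S,2S,3S)-1-bromo-2-methyl-3-{(3S)-3-methyl-3-[(triethylsilyl)oxy]pent-4-en-1-yl}-4-oxo-2-(prop-2-en-1-yl)cyclohexane-1-carboxylic acid (side chain cis to methyl and bromine) | O=C1[C@@H](CC[C@](C)(O[Si](CC)(CC)CC)C=C)[C@](C)(CC=C)[C@](Br)(C(=O)O)CC1 | intermediate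
16 | 2-thioxopyridin-1(2H)-yl ester of acid 15 (not isolated) | O=C1[C@@H](CC[C@](C)(O[Si](CC)(CC)CC)C=C)[C@](C)(CC=C)[C@](Br)(C(=O)ON2C=CC=CC2=S)CC1 | intermediate
17 | (2S,3S,4S)-4-bromo-3-methyl-2-{(3S)-3-methyl-3-[(triethylsilyl)oxy]pent-4-en-1-yl}-3-(prop-2-en-1-yl)cyclohexan-1-one (Br, methyl and side chain all cis) | O=C1[C@@H](CC[C@](C)(O[Si](CC)(CC)CC)C=C)[C@](C)(CC=C)[C@@H](Br)CC1 | intermediate
18 | (1S,2S,3R)-1-bromo-2-methyl-4-methylidene-3-{(3S)-3-methyl-3-[(triethylsilyl)oxy]pent-4-en-1-yl}-2-(prop-2-en-1-yl)cyclohexane | C=C1[C@@H](CC[C@](C)(O[Si](CC)(CC)CC)C=C)[C@](C)(CC=C)[C@@H](Br)CC1 | intermediate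
19 | 2-methylbut-3-en-2-ol | C=CC(C)(C)O | starting material
20 | (3E)-5-[(1S,2S,6R)-2-bromo-1-methyl-5-methylidene-6-{(3S)-3-methyl-3-[(triethylsilyl)oxy]pent-4-en-1-yl}cyclohexyl]-2-methylpent-3-en-2-ol | C=C1[C@@H](CC[C@](C)(O[Si](CC)(CC)CC)C=C)[C@](C)(C/C=C/C(C)(C)O)[C@@H](Br)CC1 | intermediate
21 | (1S,2S,3S,4S)-4-bromo-3-[(2E)-4-hydroxy-4-methylpent-2-en-1-yl]-1,3-dimethyl-2-{(3S)-3-methyl-3-[(triethylsilyl)oxy]pent-4-en-1-yl}cyclohexan-1-ol | C=C[C@@](C)(O[Si](CC)(CC)CC)CC[C@H]1[C@](C)(C/C=C/C(C)(C)O)[C@@H](Br)CC[C@]1(C)O | intermediate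
22 | (1S,2S,3S,4S)-4-bromo-2-[(3S)-3-hydroxy-3-methylpent-4-en-1-yl]-3-[(2E)-4-hydroxy-4-methylpent-2-en-1-yl]-1,3-dimethylcyclohexan-1-ol | C=C[C@@](C)(O)CC[C@H]1[C@](C)(C/C=C/C(C)(C)O)[C@@H](Br)CC[C@]1(C)O | target

**Summary**

Total step count: 15. Longest linear sequence: 15 steps (from 1).

**Steps most likely to fail**

Step 10. The risk is that external protonation or plain hydrolysis of the silyl enol ether competes with internal proton delivery, giving poor facial selectivity at C-2. A second risk is later epimerisation at this centre, because the keto acid formed is not the thermodynamically preferred epimer. The fallback sets out from 13 and replaces substrate control by reagent control. The silyl enol ether is protonated at −78 °C in toluene with the SnCl4 complex of 2-hydroxy-2'-methoxy-1,1'-binaphthyl (a Lewis acid-assisted chiral Brønsted acid, known for silyl enol ethers of 2-alkylcyclohexanones), using whichever antipode is matched to attack on the face anti to the ring methyl. This should give the keto aldehyde F1. Lindgren–Pinnick oxidation of F1 under the conditions of step 3 then comes back to the route at 15.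

Step 9. The risk is slow cycloaddition at the tetrasubstituted, (Z)-substituted diene terminus with the mild chiral catalyst, or insufficient facial or exo discrimination on this hindered diene. Either would erode the configuration of the quaternary carbon relative to the side-chain stereocentre. The fallback sets out from 11 and 12 and gives up catalyst control. The cycloaddition is run with a stronger achiral Lewis acid (Me2AlCl, or AlBr3/AlMe3 10:1, in toluene/CH2Cl2 at −40 to −5 °C), which is the known way to force hindered 2-silyloxy dienes to react. Because the side chain already carries a stereocentre, the two ring antipodes are formed as diastereomers: 13 and the (1R,2R)-diastereomer F2. These are separated by chromatography on a chiral stationary phase, and the route is rejoined at 13.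

Step 11. The risks are sluggish acylation of the hindered tertiary α-bromo acid, epimerisation α to the ketone during activation, and loss of bromine before the radical is reduced. The fallback sets out from 15 and avoids the activated ester altogether. The carboxylate is oxidised photocatalytically (9-mesityl-10-methylacridinium tetrafluoroborate, PhSSPh, catalytic 2,6-lutidine, CF3CH2OH, blue light), a known hydrodecarboxylation. It generates the same α-bromo radical, which is reduced by thiophenol formed in situ with the same axial hydrogen transfer, and comes back to the route at 17. No new compound is made on the way (F0).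

**Further compounds**

F1 | step 10 | (1S,2S,3S)-1-bromo-2-methyl-3-{(3S)-3-methyl-3-[(triethylsilyl)oxy]pent-4-en-1-yl}-4-oxo-2-(prop-2-en-1-yl)cyclohexane-1-carbaldehyde | O=C1[C@@H](CC[C@](C)(O[Si](CC)(CC)CC)C=C)[C@](C)(CC=C)[C@](Br)(C=O)CC1
F2 | step 9 | (1R,2R)-1-bromo-2-methyl-3-{(3S)-3-methyl-3-[(triethylsilyl)oxy]pent-4-en-1-yl}-2-(prop-2-en-1-yl)-4-{[tri(propan-2-yl)silyl]oxy}cyclohex-3-ene-1-carbaldehyde | CC(C)[Si](C(C)C)(C(C)C)OC1=C(CC[C@](C)(O[Si](CC)(CC)CC)C=C)[C@@](C)(CC=C)[C@@](Br)(C=O)CC1
F0 | step 11 | none | none
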